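**Retrosynthetic overview**
- The target comes from a protected (3R)-3-hydroxyisoflavanone by one acidic unmasking (one aryl silyl ether, two MOM ethers); C3 is set by reagent-controlled hydroxylation of the isoflavanone enolate.
- Key disconnection: C3–C1′, the chromanone α-carbon to the ring B carbon. It is made by attack of the ring B arene C–H on a chromanone-derived trivalent-iodine enolonium (an α-keto cation equivalent), so two normally nucleophilic carbons are joined.
- The ring B arene comes from O-methylation, aromatic Claisen rearrangement of a prenyl ether (gives the 1,1-dimethylallyl group), and 2,3-bis(methoxymethoxy)phenol, itself from catechol by directed ortho-metalation and oxidation.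
- The enolonium precursor is the bis-silyl enol ether of 7-hydroxychroman-4-one.
- Ring order: no ring is built; rings A and C are bought fused, ring B comes from catechol, and the halves are joined at C3.

Assumption: the stereocentre in the given SMILES is 3R (CIP order OH > C4 > C2 > aryl), and catechol, 7-hydroxychroman-4-one and both antipodes of [(8,8-dichlorocamphoryl)sulfonyl]oxaziridine are taken as purchasable.

**Step 1**
Reactants: 1 catechol
Product: 2 1,2-bis(methoxymethoxy)benzene
Conditions: NaH, MOMCl, DMF, 0 °C to rt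
Reagents that add atoms: chloromethyl methyl ether, COCCl
Why: Williamson-type O-alkylation of both phenoxides gives the bis-acetal, which later serves as the ortho-directing group and as a non-migrating, mildly removable protection.

**Step 2**
Reactants: 2 1,2-bis(methoxymethoxy)benzene
Product: 5 2,3-bis(methoxymethoxy)phenol, via aryllithium 3 (not isolated), via dimethyl arylboronate 4 (not isolated)
Conditions: n-BuLi, THF, 0 °C to rt; B(OMe)3, −78 °C to rt; then H2O2 (30% aq), NaOH, 0 °C to rt
Reagents that add atoms: hydrogen peroxide, OO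
Why: Directed ortho-metalation (the MOM ether directs lithiation to C3), borylation and oxidative C–B to C–O conversion give the phenol regiospecifically.

**Step 3**
Reactants: 5 2,3-bis(methoxymethoxy)phenol
Product: 6 1,2-bis(methoxymethoxy)-3-[(3-methylbut-2-en-1-yl)oxy]benzene
Conditions: prenyl bromide, K2CO3, acetone, reflux
Reagents that add atoms: 1-bromo-3-methylbut-2-ene, CC(C)=CCBr
Why: Williamson ether synthesis on the only free phenol, by SN2 at the primary allylic carbon.

**Step 4**
Reactants: 6 1,2-bis(methoxymethoxy)-3-[(3-methylbut-2-en-1-yl)oxy]benzene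
Product: 8 2,3-bis(methoxymethoxy)-6-(2-methylbut-3-en-2-yl)phenol, via ortho-dienone 7 (not isolated)
Conditions: PhNEt2, 190 °C, sealed tube, Ar
Reagents that add atoms: none
Why: Aromatic Claisen ([3,3]-sigmatropic) rearrangement transfers the prenyl group with allylic inversion to the only free ortho carbon, giving the 1,1-dimethylallyl group, and the amine solvent speeds enolisation of dienone 7 to the phenol.

**Step 5**
Reactants: 8 2,3-bis(methoxymethoxy)-6-(2-methylbut-3-en-2-yl)phenol
Product: 9 2-methoxy-3,4-bis(methoxymethoxy)-1-(2-methylbut-3-en-2-yl)benzene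
Conditions: MeI, K2CO3, DMF, 40 °C
Reagents that add atoms: iodomethane, CI
Why: Williamson O-methylation of the hindered phenoxide; MOM groups cannot migrate, so the oxygen pattern stays fixed.

**Step 6**
Reactants: 10 7-hydroxychroman-4-one
Product: 11 4,7-bis[(tert-butyldimethylsilyl)oxy]-2H-chromene
Conditions: TBSOTf (2.5 equiv), Et3N, CH2Cl2, 0 °C to rt
Reagents that add atoms: tert-butyldimethylsilyl trifluoromethanesulfonate, CC(C)(C)[Si](C)(C)OS(=O)(=O)C(F)(F)F
Why: Silyl triflate/amine soft enolisation silylates the phenol and converts the aryl ketone into its silyl enol ether in one operation (only C3 is enolisable).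

**Step 7 (key step)**
Reactants: 11 4,7-bis[(tert-butyldimethylsilyl)oxy]-2H-chromene; 9 2-methoxy-3,4-bis(methoxymethoxy)-1-(2-methylbut-3-en-2-yl)benzene
Product: 13 racemic 7-[(tert-butyldimethylsilyl)oxy]-3-[4-methoxy-2,3-bis(methoxymethoxy)-5-(2-methylbut-3-en-2-yl)phenyl]chroman-4-one, via trivalent-iodine enolonium 12 (not isolated)
Conditions: PhI(OH)OTs (1.1 equiv), BF3·OEt2, CH2Cl2, −78 °C, slow addition of 11; then 9 (2 equiv), −78 to −40 °C; aq NaHCO3
Reagents that add atoms: none
Why: Proposed new method: PhI(OH)OTs/BF3·OEt2 converts the enol ether into an O-bound trivalent-iodine enolate whose C3 is an α-keto cation (enolonium) equivalent, and arene 9 attacks it through its only unhindered activated C–H (ortho to the in-plane MOM oxygen, para to OMe) in a Friedel–Crafts-type SN2′ displacement of PhI, the closest known reaction type being the enolonium α-arylation of ketone silyl enol ethers with indoles and other electron-rich (hetero)arenes; the C3–H centre formed is racemic and enolisable, so it needs no control.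

**Step 8**
Reactants: 13 racemic 7-[(tert-butyldimethylsilyl)oxy]-3-[4-methoxy-2,3-bis(methoxymethoxy)-5-(2-methylbut-3-en-2-yl)phenyl]chroman-4-one
Product: 15 (3R)-7-[(tert-butyldimethylsilyl)oxy]-3-hydroxy-3-[4-methoxy-2,3-bis(methoxymethoxy)-5-(2-methylbut-3-en-2-yl)phenyl]chroman-4-one, via sodium enolate 14 (not isolated)
Conditions: NaN(SiMe3)2, THF, −78 °C; then (+)-[(8,8-dichlorocamphoryl)sulfonyl]oxaziridine, −78 °C; aq NH4Cl
Reagents that add atoms: (+)-[(8,8-dichlorocamphoryl)sulfonyl]oxaziridine, O=S1(=O)C[C@@]23CC[C@@H](C2(C)C)C(Cl)(Cl)[C@]34ON14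
Why: Davis asymmetric enolate hydroxylation, in which the chiral N-sulfonyloxaziridine transfers oxygen to one face of the tetrasubstituted sodium enolate (reagent control), expected to give 3R by analogy with the sense reported for 2-substituted 1-tetralone enolates, the antipodal reagent being available should the sense be reversed.

**Step 9**
Reactants: 15 (3R)-7-[(tert-butyldimethylsilyl)oxy]-3-hydroxy-3-[4-methoxy-2,3-bis(methoxymethoxy)-5-(2-methylbut-3-en-2-yl)phenyl]chroman-4-one
Product: 16 (3R)-3-[2,3-dihydroxy-4-methoxy-5-(2-methylbut-3-en-2-yl)phenyl]-3,7-dihydroxy-2,3-dihydro-4H-chromen-4-one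
Conditions: HCl (1.25 M in MeOH), THF, 40 °C
Reagents that add atoms: none
Why: Acid-catalysed acetal exchange of the MOM ethers and methanolysis of the aryl silyl ether release the three phenols under conditions mild enough for the tertiary α-ketol, the aryl methyl ether and the 1,1-dimethylallyl group, so C3 is untouched.

**Compound list**
1 | catechol (benzene-1,2-diol) | Oc1ccccc1O | starting material
2 | 1,2-bis(methoxymethoxy)benzene | COCOc1ccccc1OCOC | intermediate
3 | [2,3-bis(methoxymethoxy)phenyl]lithium | [Li]c1cccc(OCOC)c1OCOC | intermediate (not isolated)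
4 | dimethyl [2,3-bis(methoxymethoxy)phenyl]boronate | COB(OC)c1cccc(OCOC)c1OCOC | intermediate (not isolated)
5 | 2,3-bis(methoxymethoxy)phenol | Oc1cccc(OCOC)c1OCOC | intermediate
6 | 1,2-bis(methoxymethoxy)-3-[(3-methylbut-2-en-1-yl)oxy]benzene | CC(C)=CCOc1cccc(OCOC)c1OCOC | intermediate
7 | 2,3-bis(methoxymethoxy)-6-(2-methylbut-3-en-2-yl)cyclohexa-2,4-dien-1-one (racemic) | O=C1C(OCOC)=C(OCOC)C=CC1C(C)(C)C=C | intermediate (not isolated)
8 | 2,3-bis(methoxymethoxy)-6-(2-methylbut-3-en-2-yl)phenol | Oc1c(OCOC)c(OCOC)ccc1C(C)(C)C=C | intermediate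
9 | 2-methoxy-3,4-bis(methoxymethoxy)-1-(2-methylbut-3-en-2-yl)benzene | COc1c(OCOC)c(OCOC)ccc1C(C)(C)C=C | intermediate
10 | 7-hydroxychroman-4-one | O=C1CCOc2cc(O)ccc12 | starting material
11 | 4,7-bis[(tert-butyldimethylsilyl)oxy]-2H-chromene | CC(C)(C)[Si](C)(C)OC1=CCOc2cc(O[Si](C)(C)C(C)(C)C)ccc12 | intermediate
12 | {7-[(tert-butyldimethylsilyl)oxy]-2H-chromen-4-yl}oxy(phenyl)iodanyl 4-methylbenzenesulfonate (O-bound trivalent-iodine enolate) | Cc1ccc(cc1)S(=O)(=O)OI(OC1=CCOc2cc(O[Si](C)(C)C(C)(C)C)ccc12)c1ccccc1 | intermediate (not isolated)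
13 | racemic 7-[(tert-butyldimethylsilyl)oxy]-3-[4-methoxy-2,3-bis(methoxymethoxy)-5-(2-methylbut-3-en-2-yl)phenyl]chroman-4-one | C=CC(C)(C)c1cc(C2COc3cc(O[Si](C)(C)C(C)(C)C)ccc3C2=O)c(OCOC)c(OCOC)c1OC | intermediate
14 | sodium 7-[(tert-butyldimethylsilyl)oxy]-3-[4-methoxy-2,3-bis(methoxymethoxy)-5-(2-methylbut-3-en-2-yl)phenyl]-2H-chromen-4-olate | [Na+].[O-]C1=C(COc2cc(O[Si](C)(C)C(C)(C)C)ccc12)c1cc(C(C)(C)C=C)c(OC)c(OCOC)c1OCOC | intermediate (not isolated)
15 | (3R)-7-[(tert-butyldimethylsilyl)oxy]-3-hydroxy-3-[4-methoxy-2,3-bis(methoxymethoxy)-5-(2-methylbut-3-en-2-yl)phenyl]chroman-4-one | C=CC(C)(C)c1cc([C@@]2(O)COc3cc(O[Si](C)(C)C(C)(C)C)ccc3C2=O)c(OCOC)c(OCOC)c1OC | intermediate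
16 | (3R)-3-[2,3-dihydroxy-4-methoxy-5-(2-methylbut-3-en-2-yl)phenyl]-3,7-dihydroxy-2,3-dihydro-4H-chromen-4-one | C=CC(C)(C)c1cc([C@@]2(O)COc3cc(O)ccc3C2=O)c(O)c(O)c1OC | target

**Step count**
Total: 9 steps. Longest linear sequence: 8 steps (steps 1–5, then 7–9); step 6 is a one-step side branch.

**Steps most likely to fail**

1. Step 7. The enolonium can collapse by 1,2-hydride shift or elimination to the 7-silyloxychromone, can dimerise with unreacted 11, and arene 9 is a weaker nucleophile than the indoles for which this chemistry is established. Fallback, setting out from 9 (with 11) and returning at 13: 9 is brominated at the same carbon (NBS, MeCN, 0 °C) to give 1-bromo-4-methoxy-2,3-bis(methoxymethoxy)-5-(2-methylbut-3-en-2-yl)benzene F1. F1 is then coupled with silyl enol ether 11 through its tin enolate made in situ (Pd2(dba)3, P(t-Bu)3, Bu3SnF, toluene, 85 °C) to give 13. Here the aryl bromide is the electrophilic partner and the enolate keeps its normal polarity, so no cationic C3 species is formed.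

2. Step 8. The enantioselectivity and even the sense of induction for a 3-aryl enolate carrying an ortho MOM ether rest on analogy. Fallback, setting out from 13 and returning at 15: 13 is converted (TBSOTf, Et3N, CH2Cl2) into 4,7-bis[(tert-butyldimethylsilyl)oxy]-3-[4-methoxy-2,3-bis(methoxymethoxy)-5-(2-methylbut-3-en-2-yl)phenyl]-2H-chromene F2. F2 is epoxidised with the dioxirane from the Shi fructose-derived ketone (KHSO5, K2CO3, MeCN–dimethoxymethane–H2O, 0 °C), and the silyloxy epoxide opens to 15 (asymmetric Rubottom oxidation). The D- or L-fructose-derived catalyst is chosen as the one that gives 3R, and the terminal vinyl group is far less reactive toward the dioxirane than the enol ether.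

3. Step 4. The ortho-dienone can undergo Cope shift to the free para position (giving a para-prenyl phenol), and the product phenol can undergo abnormal Claisen chemistry at 190 °C. Fallback, setting out from 5 and returning at 9: 5 is brominated ortho to the hydroxyl (NBS, cat. i-Pr2NH, CH2Cl2, 0 °C) to give 6-bromo-2,3-bis(methoxymethoxy)phenol F3. F3 is O-methylated (MeI, K2CO3, DMF) to 1-bromo-2-methoxy-3,4-bis(methoxymethoxy)benzene F4. F4 is then coupled with 3-methylbut-2-enylboronic acid pinacol ester under Pd(OAc)2 catalysis with a biaryl monophosphine ligand that is γ-selective for 3,3-disubstituted allylboronates (K3PO4, THF–H2O, 40 °C), which installs the 1,1-dimethylallyl group at the C–Br position and gives 9.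

**Further compounds**
F1 | step 7 | 1-bromo-4-methoxy-2,3-bis(methoxymethoxy)-5-(2-methylbut-3-en-2-yl)benzene | C=CC(C)(C)c1cc(Br)c(OCOC)c(OCOC)c1OC
F2 | step 8 | 4,7-bis[(tert-butyldimethylsilyl)oxy]-3-[4-methoxy-2,3-bis(methoxymethoxy)-5-(2-methylbut-3-en-2-yl)phenyl]-2H-chromene | C=CC(C)(C)c1cc(C2=C(O[Si](C)(C)C(C)(C)C)c3ccc(O[Si](C)(C)C(C)(C)C)cc3OC2)c(OCOC)c(OCOC)c1OC
F3 | step 4 | 6-bromo-2,3-bis(methoxymethoxy)phenol | Oc1c(Br)ccc(OCOC)c1OCOC
F4 | step 4 | 1-bromo-2-methoxy-3,4-bis(methoxymethoxy)benzene | COc1c(Br)ccc(OCOC)c1OCOC
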